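## Retrosynthetic overview

1. The only ring, the 42-membered lactone, is closed at C2=C3 by an intramolecular Horner–Wadsworth–Emmons reaction (step 32); the C9, C13 and C17 carbinols are traced back to ketones that are reduced together in the last step by 1,3-anti hydroxyl-directed hydride delivery.
2. Key disconnection C16–C17: C17 is a lithiated 1,3-dithiane (acyl anion) carried by the complete C17–C50 chain; it opens the C15–C16 epoxide of a C3–C16 piece.
3. Both halves come from one C10 epoxide (C3–C12 ≡ C19–C28), built from (Z)-3-iodo-2-methylallyl alcohol, (S)-epichlorohydrin and a lithiated 2-silyl-1,3-dithiane by anion-relay (Brook) linchpin couplings; one batch of the lithiated linchpin serves all three couplings. In the east the dithianes are erased to CH2 (1,5,9-triol); in the west they stay as masked ketones.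
4. C38=C39 comes from a Z-Wittig reaction with a C39–C50 aldehyde ((R)-propylene oxide, Z-crotylboration, allylboration); C18/C19 come from a thiazolidinethione aldol on the C19 (Z)-enal.
5. Order: acyclic assembly, C16–C17 union, macrocyclization, then ketone release and triple reduction.

Assumption: the SMILES is taken literally (2E,4Z,20Z,38Z; 7S,9R,11S,13R,15S,17R,18R,19S,23R,27R,31R,41S,42S,43R,49R). Atoms keep the target's chain numbering (C1 lactone carbonyl, C41 carbinol carbon bearing the lactone oxygen, C50 terminal methyl). R/S letters quoted for intermediates are those the centre has in the target; the SMILES is authoritative. TBS = tert-butyldimethylsilyl, TES = triethylsilyl, Ipc = isopinocampheyl, "dithiane" = 1,3-dithiane-2,2-diyl at the stated carbon.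

## Route

Step 1
Reactants: 1 prop-2-yn-1-ol
Product: 3 (Z)-3-iodo-2-methylprop-2-en-1-ol, via bis(bromomagnesium) alkenyl alkoxide 2 (not isolated)
Conditions: MeMgBr (2.5 equiv), CuI (10 mol %), THF, −10 °C → rt; then I2, −10 °C
Reagents that add atoms: methylmagnesium bromide C[Mg]Br; iodine II
Why: Copper-catalysed anti-carbomagnesiation of the propargylic alkoxide puts Me on C-2 and Mg on C-3 cis to CH2O (five-membered chelate), and iodinolysis with retention gives only the Z-iodide, the geometry later needed at C4=C5 and C20=C21.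

Step 2
Reactants: 3 (Z)-3-iodo-2-methylprop-2-en-1-ol
Product: 4 (Z)-iodo allyl TBS ether
Conditions: TBSCl, imidazole, CH2Cl2, 0 °C → rt
Reagents that add atoms: tert-butyldimethylsilyl chloride CC(C)(C)[Si](C)(C)Cl
Why: Standard silylation of a primary alcohol, needed before organometallic steps.

Step 3
Reactants: 4 (Z)-iodo allyl TBS ether; 5 (S)-epichlorohydrin
Product: 8 (S)-2-[(Z)-4-(TBS-oxy)-3-methylbut-2-enyl]oxirane, via alkenylmagnesium chloride 6 (not isolated), via chlorohydrin 7 (not isolated)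
Conditions: i-PrMgCl·LiCl, THF, 0 °C → rt; CuI (10 mol %), 5, −40 → 0 °C; aqueous work-up; then powdered NaOH, Et2O, rt
Reagents that add atoms: none
Why: Iodine–magnesium exchange retains the Z geometry, copper-catalysed Grignard opening of epichlorohydrin occurs at the oxirane CH2, and base closes the chlorohydrin onto the former CH2Cl carbon (Williamson-type), so the stereocentre of (S)-epichlorohydrin is carried over untouched as C7 (S).

Step 4
Reactants: 9 2-(tert-butyldimethylsilyl)-1,3-dithiane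
Product: 10 2-lithio-2-(tert-butyldimethylsilyl)-1,3-dithiane as a titrated stock solution in Et2O
Conditions: t-BuLi, Et2O, −78 → −45 °C, 1 h; kept under argon at −30 °C
Reagents that add atoms: tert-butyllithium [Li]C(C)(C)C
Why: Deprotonation between the two sulfur atoms gives the silyl-dithiane acyl-anion linchpin, and because lithiated 1,3-dithianes keep for weeks in the cold under argon, one titrated ethereal batch supplies the three linchpin couplings (steps 5, 6 and 8).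

Step 5
Reactants: 8 allyl epoxide; 10 lithiated silyl dithiane (stock solution); 5 (S)-epichlorohydrin
Product: 14 C3–C12 epoxide (7S,11S; C9 dithiane), via lithium alkoxide 11 (not isolated), via Brook-shifted dithianyl anion 12 (not isolated), via chlorohydrin alkoxide 13 (not isolated)
Conditions: 10, Et2O, −78 °C; 8, −78 → −25 °C; then 5, HMPA/THF, −78 °C → rt
Reagents that add atoms: none
Why: Anion-relay (silyl-dithiane linchpin) coupling: acyl-anion equivalent 10 opens the epoxide at C8, HMPA triggers the 1,4-Brook shift that silylates O7 and regenerates a dithiane anion at C9, which opens (S)-epichlorohydrin at its oxirane CH2 before ring closure on warming; C11 (S) comes unchanged from epichlorohydrin.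

Step 6
Reactants: 14 C3–C12 epoxide; 10 lithiated silyl dithiane (stock solution); 5 (S)-epichlorohydrin
Product: 18 C3–C16 epoxide (7S,11S,15S; C9 and C13 dithianes), via lithium alkoxide 15 (not isolated), via Brook-shifted dithianyl anion 16 (not isolated), via chlorohydrin alkoxide 17 (not isolated)
Conditions: 10, Et2O, −78 °C; 14, −78 → −25 °C; then 5, HMPA/THF, −78 °C → rt
Reagents that add atoms: none
Why: Second anion-relay linchpin coupling of the same kind; O11 is silylated by the Brook shift and C15 (S) comes from (S)-epichlorohydrin, so the three western carbinols C7, C11 and C15 are all chiral-pool centres.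

Step 7
Reactants: 19 1-bromo-6-chlorohexane; 20 (R)-epichlorohydrin
Product: 23 (R)-2-(7-chloroheptyl)oxirane, via 6-chlorohexylmagnesium bromide 21 (not isolated), via dichloro alcohol 22 (not isolated)
Conditions: Mg, THF, rt; CuI (5 mol %), 20, −30 → 0 °C; aqueous work-up; then powdered NaOH, Et2O, rt
Reagents that add atoms: none
Why: Magnesium inserts selectively into C–Br, the copper-catalysed Grignard opens the oxirane CH2 and base closes only the chlorohydrin, leaving the remote chloride; the epichlorohydrin centre becomes C31 (R).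

Step 8
Reactants: 23 (R)-2-(7-chloroheptyl)oxirane; 10 lithiated silyl dithiane (stock solution); 14 C3–C12 epoxide (here used as C19–C28)
Product: 27 C19–C38 chloride (tetrakis-TBS ether; C25 and C29 dithianes), via C31 lithium alkoxide 24 (not isolated), via Brook-shifted C29 anion 25 (not isolated), via C27 lithium alkoxide 26 (not isolated)
Conditions: 10, Et2O, −78 °C; 23, −78 → −25 °C; 14, HMPA/THF, −78 → −30 °C; then TBSOTf, −78 → 0 °C
Reagents that add atoms: tert-butyldimethylsilyl triflate CC(C)(C)[Si](C)(C)OS(=O)(=O)C(F)(F)F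
Why: Anion-relay linchpin coupling in which 14 is mapped onto C19–C28 (its carbinols are C23 and C27 of the target): 10 opens the cheap epoxide 23 at C30 faster than it displaces the remote primary chloride, the HMPA-triggered Brook shift silylates O31, the relayed C29 anion opens the epoxide of 14 at C28, and the C27 alkoxide is silylated in the flask; C23, C27 and C31 (all R) are chiral-pool centres.

Step 9
Reactants: 27 C19–C38 bis-dithiane chloride
Product: 28 C19–C38 chloride (C25 and C29 now CH2)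
Conditions: Raney Ni (W-2, deactivated in refluxing acetone), EtOH, rt → 50 °C
Reagents that add atoms: none
Why: Hydrogenolytic desulfurization turns both linchpin carbons into methylenes and so reveals the 1,5,9-triol spacing; trisubstituted alkenes, silyl ethers and primary alkyl chlorides survive deactivated Raney Ni, and no stereocentre is touched.

Step 10
Reactants: 28 C19–C38 chloride
Product: 29 C19 allylic alcohol
Conditions: HF·pyridine, pyridine, THF, 0 °C
Reagents that add atoms: none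
Why: Buffered fluoride cleaves the primary allylic TBS ether much faster than the three secondary TBS ethers.

Step 11
Reactants: 29 C19 allylic alcohol
Product: 30 C19 (Z)-enal
Conditions: MnO2, CH2Cl2, rt
Reagents that add atoms: none
Why: Neutral allylic oxidation that does not isomerize the Z-2-methyl enal (used at once).

Step 12
Reactants: 31 (S)-4-benzyl-1,3-thiazolidine-2-thione; 32 propanoyl chloride
Product: 33 (S)-4-benzyl-3-propanoyl-1,3-thiazolidine-2-thione
Conditions: Et3N, DMAP (cat.), CH2Cl2, 0 °C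
Reagents that add atoms: none
Why: N-Acylation of the auxiliary gives the propionate unit for the C17–C19 aldol.

Step 13
Reactants: 30 C19 (Z)-enal; 33 N-propanoyl thiazolidinethione
Product: 35 syn-aldol adduct (18R,19S), via titanium enolate 34 (not isolated)
Conditions: 33 (1.5 equiv), TiCl4, i-Pr2NEt, N-methylpyrrolidinone, CH2Cl2, 0 °C; then 30, −78 → −40 °C
Reagents that add atoms: none
Why: Crimmins titanium aldol: the Z-enolate reacts through the non-chelated Zimmerman–Traxler chair to give the "Evans-syn" adduct, so the auxiliary sets C18 (R) and C19 (S) with the 18,19-syn relationship.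

Step 14
Reactants: 35 syn-aldol adduct
Product: 36 C19 TBS ether
Conditions: TBSOTf, 2,6-lutidine, CH2Cl2, −78 → 0 °C
Reagents that add atoms: tert-butyldimethylsilyl triflate CC(C)(C)[Si](C)(C)OS(=O)(=O)C(F)(F)F
Why: Silylation of the hindered allylic secondary alcohol with the triflate; prevents retro-aldol in the next step.

Step 15
Reactants: 36 C19 TBS ether
Product: 37 C17 aldehyde
Conditions: i-Bu2AlH, CH2Cl2, −78 °C
Reagents that add atoms: none
Why: N-Acyl thiazolidinethiones are reduced directly to aldehydes through a stable tetrahedral aluminate; at −78 °C C18 does not epimerize.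

Step 16
Reactants: 37 C17 aldehyde
Product: 38 C17 1,3-dithiane chloride
Conditions: HS(CH2)3SH, MgBr2·OEt2, Et2O, 0 °C → rt
Reagents that add atoms: propane-1,3-dithiol SCCCS
Why: Mild Lewis-acid thioacetalization converts the electrophilic C17 carbonyl into a latent acyl anion without touching the silyl ethers or the α-stereocentre.

Step 17
Reactants: 38 C17 dithiane chloride
Product: 39 C38 triphenylphosphonium iodide
Conditions: PPh3, NaI, i-Pr2NEt (cat.), MeCN, 80 °C
Reagents that add atoms: triphenylphosphine c1ccc(cc1)P(c1ccccc1)c1ccccc1; sodium iodide [Na+].[I-]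
Why: In situ Finkelstein exchange followed by SN2 quaternization of PPh3 at the primary carbon.

Step 18
Reactants: 40 (R)-propylene oxide; 41 6-bromohex-1-ene
Product: 43 (R)-non-8-en-2-ol, via hex-5-enylmagnesium bromide 42 (not isolated)
Conditions: Mg, THF; CuI (5 mol %), 40, −30 → 0 °C
Reagents that add atoms: none
Why: Copper-catalysed Grignard opening at the epoxide CH2; C49 (R) is taken from (R)-propylene oxide.

Step 19
Reactants: 43 (R)-non-8-en-2-ol
Product: 44 TBS ether of 43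
Conditions: TBSCl, imidazole, DMF, rt
Reagents that add atoms: tert-butyldimethylsilyl chloride CC(C)(C)[Si](C)(C)Cl
Why: Standard silylation of a secondary alcohol.

Step 20
Reactants: 44 TBS ether of 43
Product: 45 (R)-7-(TBS-oxy)octanal
Conditions: O3, CH2Cl2, −78 °C; then PPh3
Reagents that add atoms: ozone [O-][O+]=O
Why: Ozonolysis of the only alkene with reductive work-up gives the C43 aldehyde.

Step 21
Reactants: 45 (R)-7-(TBS-oxy)octanal
Product: 46 syn homoallylic alcohol (42S,43R)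
Conditions: cis-2-butene, n-BuLi, KOt-Bu, THF, −78 → −45 °C; (−)-Ipc2BOMe, −78 °C; BF3·OEt2; then 45, −78 °C; NaOH, H2O2, rt
Reagents that add atoms: cis-but-2-ene C/C=C\C
Why: Brown (Z)-crotylboration through a closed chair transition state: the Z-crotyl geometry of the borane made in the flask translates into the 42,43-syn relationship, and the (+)-α-pinene-derived Ipc ligands direct attack to the Si face of the aldehyde, which sets C43 (R) and C42 (S) under reagent control.

Step 22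
Reactants: 46 syn homoallylic alcohol
Product: 47 C43 TBS ether
Conditions: TBSOTf, 2,6-lutidine, CH2Cl2, −78 → 0 °C
Reagents that add atoms: tert-butyldimethylsilyl triflate CC(C)(C)[Si](C)(C)OS(=O)(=O)C(F)(F)F
Why: Silylation fixes C43–O as the permanent TBS ether, so C41–O can later be differentiated.

Step 23
Reactants: 47 C43 TBS ether
Product: 48 C41 aldehyde (42S,43R,49R)
Conditions: O3, CH2Cl2, −78 °C; then PPh3
Reagents that add atoms: ozone [O-][O+]=O
Why: Ozonolysis of the terminal vinyl group with neutral reductive work-up turns the crotyl adduct into the α-methyl-β-silyloxy aldehyde without epimerizing C42.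

Step 24
Reactants: 48 C41 aldehyde
Product: 49 homoallylic alcohol (41S)
Conditions: (−)-Ipc2B(allyl), Et2O, −78 °C; then NaOH, H2O2
Reagents that add atoms: (−)-B-allyldiisopinocampheylborane C=CCB([C@@H]1C[C@@H]2C[C@H]([C@H]1C)C2(C)C)[C@@H]1C[C@@H]2C[C@H]([C@H]1C)C2(C)C
Why: Brown allylboration through a chair transition state; the (+)-α-pinene-derived reagent adds to the Si face under reagent control and sets C41 (S), completing the syn,syn C41–C43 triad.

Step 25
Reactants: 49 homoallylic alcohol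
Product: 50 C41 TES ether
Conditions: TESCl, imidazole, DMF, 0 °C
Reagents that add atoms: triethylsilyl chloride CC[Si](Cl)(CC)CC
Why: The more labile TES group marks the one oxygen (O41) that must later be freed in the presence of secondary TBS ethers.

Step 26
Reactants: 50 C41 TES ether
Product: 51 C39 aldehyde
Conditions: O3, pyridine, CH2Cl2, −78 °C; then PPh3
Reagents that add atoms: ozone [O-][O+]=O
Why: Ozonolysis of the terminal alkene gives the C39 aldehyde; pyridine buffering protects the TES ether.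

Step 27
Reactants: 39 C38 phosphonium iodide; 51 C39 aldehyde
Product: 53 C17–C50 dithiane (38Z), via phosphorus ylide 52 (not isolated)
Conditions: NaN(SiMe3)2, THF, −78 °C; 51, −78 °C → rt
Reagents that add atoms: none
Why: Wittig reaction of a non-stabilized ylide under sodium-base conditions is kinetically Z-selective and gives the C38=C39 cis alkene; the dithiane C–H is far less acidic than the phosphonium α-CH2.

Step 28
Reactants: 53 C17–C50 dithiane; 18 C3–C16 epoxide
Product: 56 C3–C50 chain (tris-dithiane; C15 OTBS), via C17 lithiated dithiane 54 (not isolated), via C15 lithium alkoxide 55 (not isolated)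
Conditions: t-BuLi, THF/HMPA (9:1), −78 °C, 10 min; 18 (1.3 equiv), −78 → −30 °C; then TBSOTf, −78 → 0 °C
Reagents that add atoms: tert-butyldimethylsilyl triflate CC(C)(C)[Si](C)(C)OS(=O)(=O)C(F)(F)F
Why: Corey–Seebach umpolung: C17, an aldehyde carbon in 37, is deprotonated as its 1,3-dithiane and this acyl-anion equivalent opens the terminal epoxide at C16 (SN2 at CH2, no stereocentre touched); this joins the two halves and places the third masked ketone between the C15 and C19 oxygens, and the C15 alkoxide is silylated in the flask.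

Step 29
Reactants: 56 C3–C50 chain
Product: 57 C3,C41-diol
Conditions: HF·pyridine, pyridine, THF, 0 °C
Reagents that add atoms: none
Why: Buffered fluoride removes the primary allylic TBS (O3) and the secondary TES (O41) while the nine secondary TBS ethers stay.

Step 30
Reactants: 57 C3,C41-diol
Product: 58 C3 (Z)-enal with free C41 hydroxyl
Conditions: MnO2, CH2Cl2, rt
Reagents that add atoms: none
Why: MnO2 oxidizes only the allylic primary alcohol; the homoallylic secondary C41 hydroxyl and the dithianes are inert.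

Step 31
Reactants: 58 hydroxy enal; 59 diethylphosphonoacetic acid
Product: 60 C41 diethylphosphonoacetate
Conditions: DCC, DMAP (cat.), CH2Cl2, 0 °C → rt
Reagents that add atoms: none
Why: Steglich esterification of the only free hydroxyl installs C1–C2 and fixes the lactone oxygen at C41.

Step 32
Reactants: 60 C41 phosphonoacetate enal
Product: 61 protected 42-membered macrolactone (2E,4Z; tris-dithiane)
Conditions: LiCl, i-Pr2NEt, MeCN (1 mM), rt
Reagents that add atoms: none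
Why: Intramolecular Horner–Wadsworth–Emmons olefination under Masamune–Roush conditions closes the ring at C2=C3 with E selectivity; the mild base keeps the Z-enal geometry at C4=C5.

Step 33
Reactants: 61 protected macrolactone
Product: 62 C9,C13,C17-triketone (nonakis-TBS ether)
Conditions: PhI(OCOCF3)2, MeCN/H2O (9:1), 0 °C
Reagents that add atoms: water O
Why: Oxidative hydrolysis of the three dithianes at sulfur releases the ketones under conditions that leave alkenes, the dienoate and silyl ethers alone.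

Step 34
Reactants: 62 triketone nonakis-TBS ether
Product: 63 triketone nonaol
Conditions: HF·pyridine, THF, 0 °C → rt
Reagents that add atoms: none
Why: Acidic fluoride removes all secondary TBS ethers without base, so the β-hydroxy ketones neither eliminate nor undergo retro-aldol and C18 is not epimerized.

Step 35
Reactants: 63 triketone nonaol
Product: 64 target macrolide CNP0392687.1
Conditions: Me4NBH(OAc)3, MeCN/AcOH (1:1), −30 °C
Reagents that add atoms: none
Why: Evans–Saksena reduction: each ketone is flanked by two β-hydroxyls on the same side (C7/C11, C11/C15, C15/C19), both deliver hydride intramolecularly to the same face, and the 1,3-anti carbinols C9 (R), C13 (R) and C17 (R) are set together.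

## Compound list

1 | prop-2-yn-1-ol | C#CCO | starting material
2 | bis(bromomagnesium) (Z)-alkenyl alkoxide, BrMg–CH=C(CH3)–CH2–OMgBr | Br[Mg]OC/C(C)=C\[Mg]Br | intermediate
3 | (Z)-3-iodo-2-methylprop-2-en-1-ol | OC/C(C)=C\I | intermediate
4 | (Z)-tert-butyl[(3-iodo-2-methylprop-2-en-1-yl)oxy]dimethylsilane | CC(C)(C)[Si](C)(C)OC/C(C)=C\I | intermediate
5 | (S)-epichlorohydrin, (S)-2-(chloromethyl)oxirane | ClC[C@@H]1CO1 | starting material
6 | (Z)-[3-(TBS-oxy)-2-methylprop-1-en-1-yl]magnesium chloride | CC(C)(C)[Si](C)(C)OC/C(C)=C\[Mg]Cl | intermediate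
7 | (2S,4Z)-6-(TBS-oxy)-1-chloro-5-methylhex-4-en-2-ol | CC(C)(C)[Si](C)(C)OC/C(C)=C\C[C@H](O)CCl | intermediate
8 | (S)-2-[(Z)-4-(TBS-oxy)-3-methylbut-2-en-1-yl]oxirane (C3–C8 / C19–C24 unit) | CC(C)(C)[Si](C)(C)OC/C(C)=C\C[C@H]1CO1 | intermediate
9 | 2-(tert-butyldimethylsilyl)-1,3-dithiane | CC(C)(C)[Si](C)(C)C1SCCCS1 | starting material
10 | 2-lithio-2-(tert-butyldimethylsilyl)-1,3-dithiane (titrated Et2O stock solution) | [Li]C1(SCCCS1)[Si](C)(C)C(C)(C)C | intermediate
11 | lithium alkoxide from 8 + 10: C3 OTBS, 4Z alkene, C7 OLi (7S), C9 = 2-TBS-dithiane carbon | CC(C)(C)[Si](C)(C)OC/C(C)=C\C[C@H](O[Li])CC1(SCCCS1)[Si](C)(C)C(C)(C)C | intermediate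
12 | Brook-shifted anion: C7 OTBS, C9 = 2-lithio-dithiane carbon | CC(C)(C)[Si](C)(C)OC/C(C)=C\C[C@H](O[Si](C)(C)C(C)(C)C)CC1([Li])SCCCS1 | intermediate
13 | lithium chlorohydrin alkoxide: C9 dithiane, C11 OLi (11S), C12 Cl | CC(C)(C)[Si](C)(C)OC/C(C)=C\C[C@H](O[Si](C)(C)C(C)(C)C)CC1(SCCCS1)C[C@H](O[Li])CCl | intermediate
14 | C3–C12 epoxide: C3 OTBS, (4Z)-4-methyl alkene, C7 OTBS (7S), C9 dithiane, C11–C12 oxirane (11S); the same compound is the C19–C28 unit (23R, 27R in target terms) | CC(C)(C)[Si](C)(C)OC/C(C)=C\C[C@H](O[Si](C)(C)C(C)(C)C)CC1(SCCCS1)C[C@H]2CO2 | intermediate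
15 | lithium alkoxide from 14 + 10: C11 OLi, C13 = 2-TBS-dithiane carbon | CC(C)(C)[Si](C)(C)OC/C(C)=C\C[C@H](O[Si](C)(C)C(C)(C)C)CC1(SCCCS1)C[C@H](O[Li])CC2(SCCCS2)[Si](C)(C)C(C)(C)C | intermediate
16 | Brook-shifted anion: C11 OTBS, C13 = 2-lithio-dithiane carbon | CC(C)(C)[Si](C)(C)OC/C(C)=C\C[C@H](O[Si](C)(C)C(C)(C)C)CC1(SCCCS1)C[C@H](O[Si](C)(C)C(C)(C)C)CC2([Li])SCCCS2 | intermediate
17 | lithium chlorohydrin alkoxide: C13 dithiane, C15 OLi (15S), C16 Cl | CC(C)(C)[Si](C)(C)OC/C(C)=C\C[C@H](O[Si](C)(C)C(C)(C)C)CC1(SCCCS1)C[C@H](O[Si](C)(C)C(C)(C)C)CC2(SCCCS2)C[C@H](O[Li])CCl | intermediate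
18 | C3–C16 epoxide (western fragment): C3, C7, C11 OTBS (7S,11S), C9 and C13 dithianes, C15–C16 oxirane (15S) | CC(C)(C)[Si](C)(C)OC/C(C)=C\C[C@H](O[Si](C)(C)C(C)(C)C)CC1(SCCCS1)C[C@H](O[Si](C)(C)C(C)(C)C)CC2(SCCCS2)C[C@H]3CO3 | intermediate
19 | 1-bromo-6-chlorohexane | ClCCCCCCBr | starting material
20 | (R)-epichlorohydrin, (R)-2-(chloromethyl)oxirane | ClC[C@H]1CO1 | starting material
21 | (6-chlorohexyl)magnesium bromide | ClCCCCCC[Mg]Br | intermediate
22 | (R)-1,9-dichlorononan-2-ol | ClCCCCCCC[C@@H](O)CCl | intermediate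
23 | (R)-2-(7-chloroheptyl)oxirane (C30–C38 unit) | ClCCCCCCC[C@@H]1CO1 | intermediate
24 | lithium alkoxide from 23 + 10: C31 OLi (31R), C29 = 2-TBS-dithiane carbon, C38 Cl | ClCCCCCCC[C@@H](O[Li])CC1(SCCCS1)[Si](C)(C)C(C)(C)C | intermediate
25 | Brook-shifted anion: C31 OTBS, C29 = 2-lithio-dithiane carbon, C38 Cl | ClCCCCCCC[C@@H](O[Si](C)(C)C(C)(C)C)CC1([Li])SCCCS1 | intermediate
26 | lithium alkoxide: C19–C38 chain, C19/C23/C31 OTBS, C25 and C29 dithianes, C27 OLi, C38 Cl | CC(C)(C)[Si](C)(C)OC/C(C)=C\C[C@H](O[Si](C)(C)C(C)(C)C)CC1(SCCCS1)C[C@H](O[Li])CC2(SCCCS2)C[C@H](O[Si](C)(C)C(C)(C)C)CCCCCCCCl | intermediate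
27 | C19–C38 chloride: C19 OTBS (primary), (20Z)-20-methyl alkene, C23/C27/C31 OTBS (23R,27R,31R), dithianes at C25 and C29 | CC(C)(C)[Si](C)(C)OC/C(C)=C\C[C@H](O[Si](C)(C)C(C)(C)C)CC1(SCCCS1)C[C@H](O[Si](C)(C)C(C)(C)C)CC2(SCCCS2)C[C@H](O[Si](C)(C)C(C)(C)C)CCCCCCCCl | intermediate
28 | C19–C38 chloride after desulfurization: C19 OTBS, 20Z alkene, C23/C27/C31 OTBS | CC(C)(C)[Si](C)(C)OC/C(C)=C\C[C@H](O[Si](C)(C)C(C)(C)C)CCC[C@H](O[Si](C)(C)C(C)(C)C)CCC[C@H](O[Si](C)(C)C(C)(C)C)CCCCCCCCl | intermediate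
29 | C19 allylic alcohol of 28 | OC/C(C)=C\C[C@H](O[Si](C)(C)C(C)(C)C)CCC[C@H](O[Si](C)(C)C(C)(C)C)CCC[C@H](O[Si](C)(C)C(C)(C)C)CCCCCCCCl | intermediate
30 | C19 (Z)-2-methyl enal (C19–C38) | O=C/C(C)=C\C[C@H](O[Si](C)(C)C(C)(C)C)CCC[C@H](O[Si](C)(C)C(C)(C)C)CCC[C@H](O[Si](C)(C)C(C)(C)C)CCCCCCCCl | intermediate
31 | (S)-4-benzyl-1,3-thiazolidine-2-thione | S=C1N[C@@H](Cc2ccccc2)CS1 | starting material
32 | propanoyl chloride | CCC(Cl)=O | starting material
33 | (S)-4-benzyl-3-propanoyl-1,3-thiazolidine-2-thione | CCC(=O)N1C(=S)SC[C@@H]1Cc1ccccc1 | intermediate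
34 | trichlorotitanium (Z)-enolate of 33 | C/C=C(\O[Ti](Cl)(Cl)Cl)N1C(=S)SC[C@@H]1Cc1ccccc1 | intermediate
35 | aldol adduct: N-acyl thiazolidinethione at C17, C18 Me (18R), C19 OH (19S), rest as 30 | S=C1SC[C@H](Cc2ccccc2)N1C(=O)[C@@H](C)[C@H](O)/C(C)=C\C[C@H](O[Si](C)(C)C(C)(C)C)CCC[C@H](O[Si](C)(C)C(C)(C)C)CCC[C@H](O[Si](C)(C)C(C)(C)C)CCCCCCCCl | intermediate
36 | C19 TBS ether of 35 | S=C1SC[C@H](Cc2ccccc2)N1C(=O)[C@@H](C)[C@H](O[Si](C)(C)C(C)(C)C)/C(C)=C\C[C@H](O[Si](C)(C)C(C)(C)C)CCC[C@H](O[Si](C)(C)C(C)(C)C)CCC[C@H](O[Si](C)(C)C(C)(C)C)CCCCCCCCl | intermediate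
37 | C17 aldehyde (C17–C38): C18 Me, C19/C23/C27/C31 OTBS, 20Z, C38 Cl | O=C[C@@H](C)[C@H](O[Si](C)(C)C(C)(C)C)/C(C)=C\C[C@H](O[Si](C)(C)C(C)(C)C)CCC[C@H](O[Si](C)(C)C(C)(C)C)CCC[C@H](O[Si](C)(C)C(C)(C)C)CCCCCCCCl | intermediate
38 | C17 1,3-dithiane of 37 | S1CCCSC1[C@@H](C)[C@H](O[Si](C)(C)C(C)(C)C)/C(C)=C\C[C@H](O[Si](C)(C)C(C)(C)C)CCC[C@H](O[Si](C)(C)C(C)(C)C)CCC[C@H](O[Si](C)(C)C(C)(C)C)CCCCCCCCl | intermediate
39 | C38 triphenylphosphonium iodide of 38 | S1CCCSC1[C@@H](C)[C@H](O[Si](C)(C)C(C)(C)C)/C(C)=C\C[C@H](O[Si](C)(C)C(C)(C)C)CCC[C@H](O[Si](C)(C)C(C)(C)C)CCC[C@H](O[Si](C)(C)C(C)(C)C)CCCCCCC[P+](c1ccccc1)(c1ccccc1)c1ccccc1.[I-] | intermediate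
40 | (R)-propylene oxide, (R)-2-methyloxirane | C[C@@H]1CO1 | starting material
41 | 6-bromohex-1-ene | C=CCCCCBr | starting material
42 | hex-5-en-1-ylmagnesium bromide | C=CCCCC[Mg]Br | intermediate
43 | (R)-non-8-en-2-ol | C=CCCCCC[C@@H](C)O | intermediate
44 | (R)-tert-butyldimethyl(non-8-en-2-yloxy)silane | C=CCCCCC[C@@H](C)O[Si](C)(C)C(C)(C)C | intermediate
45 | (R)-7-(TBS-oxy)octanal (C43–C50) | O=CCCCCC[C@@H](C)O[Si](C)(C)C(C)(C)C | intermediate
46 | syn homoallylic alcohol, 10-(TBS-oxy)-3-methylundec-1-en-4-ol: vinyl on C42, C42 Me (42S), C43 OH (43R), C49 OTBS (49R) | C=C[C@@H](C)[C@H](O)CCCCC[C@@H](C)O[Si](C)(C)C(C)(C)C | intermediate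
47 | C43 TBS ether of 46 | C=C[C@@H](C)[C@H](O[Si](C)(C)C(C)(C)C)CCCCC[C@@H](C)O[Si](C)(C)C(C)(C)C | intermediate
48 | C41 aldehyde: 3,9-bis(TBS-oxy)-2-methyldecanal (42S,43R,49R) | O=C[C@@H](C)[C@H](O[Si](C)(C)C(C)(C)C)CCCCC[C@@H](C)O[Si](C)(C)C(C)(C)C | intermediate
49 | homoallylic alcohol: allyl on C41, C41 OH (41S), C42 Me, C43/C49 OTBS | C=CC[C@H](O)[C@@H](C)[C@H](O[Si](C)(C)C(C)(C)C)CCCCC[C@@H](C)O[Si](C)(C)C(C)(C)C | intermediate
50 | C41 TES ether of 49 | C=CC[C@H](O[Si](CC)(CC)CC)[C@@H](C)[C@H](O[Si](C)(C)C(C)(C)C)CCCCC[C@@H](C)O[Si](C)(C)C(C)(C)C | intermediate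
51 | C39 aldehyde (C39–C50): C41 OTES, C42 Me, C43/C49 OTBS (41S,42S,43R,49R) | O=CC[C@H](O[Si](CC)(CC)CC)[C@@H](C)[C@H](O[Si](C)(C)C(C)(C)C)CCCCC[C@@H](C)O[Si](C)(C)C(C)(C)C | intermediate
52 | C38 triphenylphosphonium ylide from 39 | S1CCCSC1[C@@H](C)[C@H](O[Si](C)(C)C(C)(C)C)/C(C)=C\C[C@H](O[Si](C)(C)C(C)(C)C)CCC[C@H](O[Si](C)(C)C(C)(C)C)CCC[C@H](O[Si](C)(C)C(C)(C)C)CCCCCCC=P(c1ccccc1)(c1ccccc1)c1ccccc1 | intermediate
53 | C17–C50 eastern fragment: C17 dithiane (2-H), C18 Me, C19/C23/C27/C31/C43/C49 OTBS, C41 OTES, 20Z and 38Z alkenes | S1CCCSC1[C@@H](C)[C@H](O[Si](C)(C)C(C)(C)C)/C(C)=C\C[C@H](O[Si](C)(C)C(C)(C)C)CCC[C@H](O[Si](C)(C)C(C)(C)C)CCC[C@H](O[Si](C)(C)C(C)(C)C)CCCCCC/C=C\C[C@H](O[Si](CC)(CC)CC)[C@@H](C)[C@H](O[Si](C)(C)C(C)(C)C)CCCCC[C@@H](C)O[Si](C)(C)C(C)(C)C | intermediate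
54 | 2-lithio derivative of 53 (C17 carbanion) | [Li]C1(SCCCS1)[C@@H](C)[C@H](O[Si](C)(C)C(C)(C)C)/C(C)=C\C[C@H](O[Si](C)(C)C(C)(C)C)CCC[C@H](O[Si](C)(C)C(C)(C)C)CCC[C@H](O[Si](C)(C)C(C)(C)C)CCCCCC/C=C\C[C@H](O[Si](CC)(CC)CC)[C@@H](C)[C@H](O[Si](C)(C)C(C)(C)C)CCCCC[C@@H](C)O[Si](C)(C)C(C)(C)C | intermediate
55 | C15 lithium alkoxide of the C3–C50 chain (dithianes at C9, C13, C17) | CC(C)(C)[Si](C)(C)OC/C(C)=C\C[C@H](O[Si](C)(C)C(C)(C)C)CC1(SCCCS1)C[C@H](O[Si](C)(C)C(C)(C)C)CC2(SCCCS2)C[C@H](O[Li])CC3(SCCCS3)[C@@H](C)[C@H](O[Si](C)(C)C(C)(C)C)/C(C)=C\C[C@H](O[Si](C)(C)C(C)(C)C)CCC[C@H](O[Si](C)(C)C(C)(C)C)CCC[C@H](O[Si](C)(C)C(C)(C)C)CCCCCC/C=C\C[C@H](O[Si](CC)(CC)CC)[C@@H](C)[C@H](O[Si](C)(C)C(C)(C)C)CCCCC[C@@H](C)O[Si](C)(C)C(C)(C)C | intermediate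
56 | C3–C50 chain: TBS ethers at O3, O7, O11, O15, O19, O23, O27, O31, O43, O49; TES at O41; dithianes at C9, C13, C17; 4Z, 20Z, 38Z | CC(C)(C)[Si](C)(C)OC/C(C)=C\C[C@H](O[Si](C)(C)C(C)(C)C)CC1(SCCCS1)C[C@H](O[Si](C)(C)C(C)(C)C)CC2(SCCCS2)C[C@H](O[Si](C)(C)C(C)(C)C)CC3(SCCCS3)[C@@H](C)[C@H](O[Si](C)(C)C(C)(C)C)/C(C)=C\C[C@H](O[Si](C)(C)C(C)(C)C)CCC[C@H](O[Si](C)(C)C(C)(C)C)CCC[C@H](O[Si](C)(C)C(C)(C)C)CCCCCC/C=C\C[C@H](O[Si](CC)(CC)CC)[C@@H](C)[C@H](O[Si](C)(C)C(C)(C)C)CCCCC[C@@H](C)O[Si](C)(C)C(C)(C)C | intermediate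
57 | C3,C41-diol of 56 (nine secondary TBS ethers kept) | OC/C(C)=C\C[C@H](O[Si](C)(C)C(C)(C)C)CC1(SCCCS1)C[C@H](O[Si](C)(C)C(C)(C)C)CC2(SCCCS2)C[C@H](O[Si](C)(C)C(C)(C)C)CC3(SCCCS3)[C@@H](C)[C@H](O[Si](C)(C)C(C)(C)C)/C(C)=C\C[C@H](O[Si](C)(C)C(C)(C)C)CCC[C@H](O[Si](C)(C)C(C)(C)C)CCC[C@H](O[Si](C)(C)C(C)(C)C)CCCCCC/C=C\C[C@H](O)[C@@H](C)[C@H](O[Si](C)(C)C(C)(C)C)CCCCC[C@@H](C)O[Si](C)(C)C(C)(C)C | intermediate
58 | C3 (Z)-enal with free C41 OH | O=C/C(C)=C\C[C@H](O[Si](C)(C)C(C)(C)C)CC1(SCCCS1)C[C@H](O[Si](C)(C)C(C)(C)C)CC2(SCCCS2)C[C@H](O[Si](C)(C)C(C)(C)C)CC3(SCCCS3)[C@@H](C)[C@H](O[Si](C)(C)C(C)(C)C)/C(C)=C\C[C@H](O[Si](C)(C)C(C)(C)C)CCC[C@H](O[Si](C)(C)C(C)(C)C)CCC[C@H](O[Si](C)(C)C(C)(C)C)CCCCCC/C=C\C[C@H](O)[C@@H](C)[C@H](O[Si](C)(C)C(C)(C)C)CCCCC[C@@H](C)O[Si](C)(C)C(C)(C)C | intermediate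
59 | diethylphosphonoacetic acid | CCOP(=O)(CC(=O)O)OCC | starting material
60 | C41 diethylphosphonoacetate of 58 | O=C/C(C)=C\C[C@H](O[Si](C)(C)C(C)(C)C)CC1(SCCCS1)C[C@H](O[Si](C)(C)C(C)(C)C)CC2(SCCCS2)C[C@H](O[Si](C)(C)C(C)(C)C)CC3(SCCCS3)[C@@H](C)[C@H](O[Si](C)(C)C(C)(C)C)/C(C)=C\C[C@H](O[Si](C)(C)C(C)(C)C)CCC[C@H](O[Si](C)(C)C(C)(C)C)CCC[C@H](O[Si](C)(C)C(C)(C)C)CCCCCC/C=C\C[C@H](OC(=O)CP(=O)(OCC)OCC)[C@@H](C)[C@H](O[Si](C)(C)C(C)(C)C)CCCCC[C@@H](C)O[Si](C)(C)C(C)(C)C | intermediate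
61 | protected macrolactone: (2E,4Z,20Z,38Z), dithianes at C9, C13, C17, nine secondary TBS ethers | CC1=C/C[C@H](O[Si](C)(C)C(C)(C)C)CC2(SCCCS2)C[C@H](O[Si](C)(C)C(C)(C)C)CC3(SCCCS3)C[C@H](O[Si](C)(C)C(C)(C)C)CC4(SCCCS4)[C@@H](C)[C@H](O[Si](C)(C)C(C)(C)C)/C(C)=C\C[C@H](O[Si](C)(C)C(C)(C)C)CCC[C@H](O[Si](C)(C)C(C)(C)C)CCC[C@H](O[Si](C)(C)C(C)(C)C)CCCCCC/C=C\C[C@@H]([C@@H](C)[C@H](O[Si](C)(C)C(C)(C)C)CCCCC[C@@H](C)O[Si](C)(C)C(C)(C)C)OC(=O)\C=C\1 | intermediate
62 | macrolactone C9,C13,C17-triketone, nine secondary TBS ethers | CC1=C/C[C@H](O[Si](C)(C)C(C)(C)C)CC(=O)C[C@H](O[Si](C)(C)C(C)(C)C)CC(=O)C[C@H](O[Si](C)(C)C(C)(C)C)CC(=O)[C@@H](C)[C@H](O[Si](C)(C)C(C)(C)C)/C(C)=C\C[C@H](O[Si](C)(C)C(C)(C)C)CCC[C@H](O[Si](C)(C)C(C)(C)C)CCC[C@H](O[Si](C)(C)C(C)(C)C)CCCCCC/C=C\C[C@@H]([C@@H](C)[C@H](O[Si](C)(C)C(C)(C)C)CCCCC[C@@H](C)O[Si](C)(C)C(C)(C)C)OC(=O)\C=C\1 | intermediate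
63 | macrolactone C9,C13,C17-triketone nonaol (free OH at C7, C11, C15, C19, C23, C27, C31, C43, C49) | CC1=C/C[C@H](O)CC(=O)C[C@H](O)CC(=O)C[C@H](O)CC(=O)[C@@H](C)[C@H](O)/C(C)=C\C[C@H](O)CCC[C@H](O)CCC[C@H](O)CCCCCC/C=C\C[C@@H]([C@@H](C)[C@H](O)CCCCC[C@@H](C)O)OC(=O)\C=C\1 | intermediate
64 | CNP0392687.1 (2E,4Z,20Z,38Z; 7S,9R,11S,13R,15S,17R,18R,19S,23R,27R,31R,41S,42S,43R,49R) | CC1=C/C[C@H](O)C[C@@H](O)C[C@H](O)C[C@@H](O)C[C@H](O)C[C@@H](O)[C@@H](C)[C@H](O)/C(C)=C\C[C@H](O)CCC[C@H](O)CCC[C@H](O)CCCCCC/C=C\C[C@@H]([C@@H](C)[C@H](O)CCCCC[C@@H](C)O)OC(=O)\C=C\1 | target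

## Step count and risks

Total: 35 steps. Longest linear sequence: 22 steps (1–3, 5, 8–11, 13–17, 27–35).

Three steps most likely to fail:

Step 9 (Raney Ni desulfurization next to a trisubstituted alkene, an allylic silyl ether and an alkyl chloride). If alkene reduction, isomerization or C–Cl loss intrudes, the sulfur is removed through the carbonyl instead. The fallback sets out from 27 and comes back at 28. PhI(OCOCF3)2 in wet MeCN gives the C25,C29-diketone F1. NaBH4 reduces it to the diol (epimer mixture at C25/C29, of no consequence) F2. 1,1'-Thiocarbonyldiimidazole without strong base (no silyl migration) gives the bis(imidazol-1-ylthiocarbonyl) ester F3. Barton–McCombie deoxygenation (Bu3SnH, AIBN, toluene, 110 °C) then gives 28.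

Step 28 (union of the two halves). The branched, β-silyloxy dithiane anion 54 must open the epoxide of a second large fragment. If this stalls, the bond joining the large pieces is moved to C13–C14. The fallback sets out from 53 and 14 and comes back at 56. 53 is lithiated to 54 as before but quenched with a large excess of small (R)-epichlorohydrin 20, which gives on warming the C17-dithianyl C14–C15 epoxide F4. Epoxide 14 is then treated with stock reagent 10 and HMPA so that it passes through 15 and the unbranched, Brook-generated anion 16 as in step 6. Anion 16 opens F4 at C14 to give the same alkoxide 55, which TBSOTf converts to 56. The hindered anion then only has to meet a small electrophile, and the fragment union uses a relay-generated anion instead of a deprotonation.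

Step 35 (triple directed reduction, with the sensitive 1,5-diketone polyol 63 made in steps 33–34). If the silylated or free triketone degrades by β-elimination or intramolecular aldol before it can be reduced, the order of unmasking is inverted so that the ketones exist only in the presence of the hydride. The fallback sets out from 61 and comes back at 63. HF·pyridine first gives the nonaol tris-dithiane macrolide F5, which is stable and can be purified. PhI(OCOCF3)2 in wet MeCN at 0 °C then releases the three ketones to give 63, which is not isolated; AcOH and Me4NBH(OAc)3 are added to the same flask at −30 °C to give 64.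

Further compounds
F1 | step 9 | C19–C38 chloride C25,C29-diketone (C19/C23/C27/C31 OTBS, 20Z) | CC(C)(C)[Si](C)(C)OC/C(C)=C\C[C@H](O[Si](C)(C)C(C)(C)C)CC(=O)C[C@H](O[Si](C)(C)C(C)(C)C)CC(=O)C[C@H](O[Si](C)(C)C(C)(C)C)CCCCCCCCl
F2 | step 9 | C25,C29-diol from F1 (epimer mixture at C25 and C29) | CC(C)(C)[Si](C)(C)OC/C(C)=C\C[C@H](O[Si](C)(C)C(C)(C)C)CC(O)C[C@H](O[Si](C)(C)C(C)(C)C)CC(O)C[C@H](O[Si](C)(C)C(C)(C)C)CCCCCCCCl
F3 | step 9 | C25,C29-bis(imidazol-1-ylthiocarbonyl) ester of F2 | CC(C)(C)[Si](C)(C)OC/C(C)=C\C[C@H](O[Si](C)(C)C(C)(C)C)CC(OC(=S)n1ccnc1)C[C@H](O[Si](C)(C)C(C)(C)C)CC(OC(=S)n1ccnc1)C[C@H](O[Si](C)(C)C(C)(C)C)CCCCCCCCl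
F4 | step 28 | C14–C50 epoxide: C14–C15 oxirane on C16 (C15 as in the target), C17 dithiane, remainder as 53 | C1O[C@@H]1CC2(SCCCS2)[C@@H](C)[C@H](O[Si](C)(C)C(C)(C)C)/C(C)=C\C[C@H](O[Si](C)(C)C(C)(C)C)CCC[C@H](O[Si](C)(C)C(C)(C)C)CCC[C@H](O[Si](C)(C)C(C)(C)C)CCCCCC/C=C\C[C@H](O[Si](CC)(CC)CC)[C@@H](C)[C@H](O[Si](C)(C)C(C)(C)C)CCCCC[C@@H](C)O[Si](C)(C)C(C)(C)C
F5 | step 35 | macrolactone nonaol with dithianes at C9, C13, C17 | CC1=C/C[C@H](O)CC2(SCCCS2)C[C@H](O)CC3(SCCCS3)C[C@H](O)CC4(SCCCS4)[C@@H](C)[C@H](O)/C(C)=C\C[C@H](O)CCC[C@H](O)CCC[C@H](O)CCCCCC/C=C\C[C@@H]([C@@H](C)[C@H](O)CCCCC[C@@H](C)O)OC(=O)\C=C\1
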